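3 questions stand on two flasks that differ in temperature, and in both the starting material has two takers, the enzyme and its own self-condensation.

| flask | starting material | second substrate | free enzyme | temperature | time |
|---|---|---|---|---|---|
| beta | 0.20 mM | 0.400 mM (fed, over 40 s) | 0.0018 µM | 17 °C | 6.0 min |
| theta | 0.20 mM | 0.400 mM (fed, over 40 s) | 0.0018 µM | 37 °C | 6.0 min |

    2 starting material → self-condensation product (k1 = 330 M⁻¹ s⁻¹, Ea1 = 35.0 kJ mol⁻¹)
    second substrate → decomposed reagent (k2 = 0.0059 s⁻¹, Ea2 = 79.0 kJ mol⁻¹)
    free enzyme + free enzyme ⇌ resting dimer (K3 = 1.4 × 10⁸ M⁻¹, k3 = 2.8 × 10⁷ M⁻¹ s⁻¹, Ea3 = 18.0 kJ mol⁻¹, ΔH3 = −11.0 kJ mol⁻¹)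
    first complex → loaded enzyme + first product (k4 = 7000 s⁻¹, Ea4 = 53.0 kJ mol⁻¹)
    second substrate + loaded enzyme ⇌ second complex (K5 = 78000 M⁻¹, k5 = 3.0 × 10⁸ M⁻¹ s⁻¹, Ea5 = 12.0 kJ mol⁻¹, ΔH5 = 7.00 kJ mol⁻¹)
    starting material + free enzyme ⇌ first complex (K6 = 11000 M⁻¹, k6 = 2.7 × 10⁸ M⁻¹ s⁻¹, Ea6 = 13.0 kJ mol⁻¹, ΔH6 = 8.00 kJ mol⁻¹)
    second complex → free enzyme + target (k7 = 8200 s⁻¹, Ea7 = 59.0 kJ mol⁻¹)
    free enzyme → unfolded enzyme (k8 = 3.3 × 10⁻⁴ s⁻¹, Ea8 = 263 kJ mol⁻¹)
    (constants at 37 °C)

- a species is counted by the starting material in it: one self-condensation product counts as two
- where a step has two of a species, its rate is k times that concentration squared, and two are used at each turn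
- the list of constants is for 37 °C, to be carried to other temperatures by the activation energies and enthalpies

- the best flask by amount of target, in percent of the starting material charged; "all alike" if 1.5 percentage points covers them all (beta / theta / all alike)
- amount of target at the end, in percent of the starting material charged, beta
- amount of target at the end, in percent of the starting material charged, theta

One round of the enzyme costs the time of the step from first complex plus that of the step from second complex, so its cap in theta (the limiting rate, Vmax) is 6.80 µM s⁻¹. That is less than the feed of second substrate at 10.0 µM s⁻¹, so the throughput, taken as the slower of cap and feed, is the cap. In theta, self-condensation matches that throughput at 0.101 mM: this is the crossing concentration, the level of [starting material] at which self-condensation consumes it as fast as the enzyme does.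

At that level the half-life by self-condensation is 14.9 s, and in that time the capped enzyme turns over 0.101 mM, the same level again. The reckoning by hand therefore puts the target near crossing concentration over charge, 50.7% in theta, assuming that the whole enzyme charge stays in its working round and saturated.

In beta the cap drops to 1.53 µM s⁻¹ and the self-condensation constant to 129 M⁻¹ s⁻¹. In powers of ten these are falls of 0.648 and 0.406. The crossing concentration goes as the square root of throughput over constant, so in powers of ten it falls by half of the gap between those two falls, 0.121. Beta's crossing concentration is then 0.0768 mM, a share of 38.4%, lower than theta's.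

The forecast names theta, with 34% for beta and 39% for theta, on the ground that self-condensation “competes directly with an enzyme capped near its turnover limit”. Its numbers stand below the reckoning by hand, by 4.4 percentage points in beta and by 12 points in theta.

The simulation gives 33.3% for beta and 39.5% for theta, so theta leads and the forecast held.

In theta a fraction 0.7 of the starting material is converted by 11.7 s, shorter than the 29.4 s the cap needs for the whole charge, and the target reads 77.9% of the share reckoned from the crossing concentration. In the neighbour of theta charged with 0.16 mM of second substrate, taken as fed over the same 40 s, the feed of 4.00 µM s⁻¹ is below the cap, so the reckoning takes the feed as throughput and gives a crossing concentration of 0.0778 mM and a share of 38.9%; that flask ends at 35.2% target.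

(The rate constants were drawn at random within sensible limits, and the outcome is calculated.)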